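**Retrosynthetic overview**
- The target is cut at the methyl-bearing sp2 carbon of the trisubstituted alkene nearest the cyclohexane. This carbon carries two carbon substituents (the CH2CH2 arm of the ring and a methyl) and is doubly bonded to a CH, so it maps onto a CCl2= terminus. A one-pot double Negishi coupling joins the 11-carbon ring fragment A (as alkylzinc), the 13-carbon dienyl butenolide fragment B (as 1,1-dichloroalkene) and one methyl (Me2Zn), and fixes the E geometry.
- Fragment A: the single stereocentre is set by a CBS reduction and carried onto the ring by a Johnson–Claisen [3,3] shift; ozonolysis and methylenation turn the resulting ethylidene into the exocyclic methylidene.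
- Fragment B: a Negishi coupling on 4-bromofuranone, acetal hydrolysis and gem-dichloro-olefination, then the same double coupling (acetal-bearing alkylzinc, then Me2Zn) build the second E-alkene; hydrolysis and a second gem-dichloro-olefination give the coupling partner.
- Ring order: no ring is closed in the route. The cyclohexane (from 3-methylcyclohexenone) and the butenolide (from 4-bromofuranone) are carried from the starting materials; fragment A is finished first (steps 1–8), fragment B second (steps 9–14).

Key step: step 15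

Remark: 4-bromofuran-2(5H)-one and [2-(1,3-dioxolan-2-yl)ethyl]zinc bromide (THF solution) are taken as purchased; the zinc reagent can otherwise be made from 2-(2-bromoethyl)-1,3-dioxolane and zinc dust.

**Step 1**
Reactants: 1 3-methylcyclohex-2-en-1-one
Product: 3 3,3-dimethylcyclohex-1-en-1-yl trifluoromethanesulfonate, via bromomagnesium enolate 2 (not isolated)
Conditions: MeMgBr, CuBr·SMe2 (5 mol%), THF, −30 °C; then PhNTf2, THF/DMPU, −30 °C → rt
Reagents that add atoms: methylmagnesium bromide, C[Mg]Br; N-phenylbis(trifluoromethanesulfonimide), O=S(=O)(N(c1ccccc1)S(=O)(=O)C(F)(F)F)C(F)(F)F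
Why: Copper-catalysed conjugate addition of the methyl Grignard reagent builds the gem-dimethyl carbon and gives the enolate regiospecifically on the side of that quaternary carbon, so enolate trapping by O-triflation fixes the alkene position needed later, and no stereocentre is formed.

**Step 2**
Reactants: 3 3,3-dimethylcyclohex-1-en-1-yl trifluoromethanesulfonate
Product: 5 1-(3,3-dimethylcyclohex-1-en-1-yl)ethan-1-one, via ethoxydiene 4 (not isolated)
Conditions: tributyl(1-ethoxyethenyl)stannane, Pd(PPh3)4 (3 mol%), LiCl, THF, reflux; then 1 M HCl, rt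
Reagents that add atoms: tributyl(1-ethoxyethenyl)stannane, CCCC[Sn](CCCC)(CCCC)C(=C)OCC; water, O
Why: Stille coupling of the enol triflate with the 1-ethoxyvinyl stannane (an acetyl anion equivalent) followed by acid hydrolysis of the enol ether should give the conjugated methyl ketone.

**Step 3**
Reactants: 5 1-(3,3-dimethylcyclohex-1-en-1-yl)ethan-1-one
Product: 6 (1R)-1-(3,3-dimethylcyclohex-1-en-1-yl)ethan-1-ol
Conditions: (S)-2-methyl-CBS-oxazaborolidine (15 mol%), catecholborane, toluene, −78 °C
Reagents that add atoms: none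
Why: Corey–Bakshi–Shibata reduction, in which the alkenyl group acts as the large substituent so that the (S)-oxazaborolidine delivers hydride to the face that gives the (R)-carbinol, while catecholborane at low temperature reduces 1,2 without touching the alkene.

**Step 4**
Reactants: 6 (1R)-1-(3,3-dimethylcyclohex-1-en-1-yl)ethan-1-ol
Product: 8 ethyl 2-[(1S,2E)-2-ethylidene-6,6-dimethylcyclohexyl]acetate, via ketene acetal 7 (not isolated)
Conditions: MeC(OEt)3 (6 equiv), EtCO2H (10 mol%), 140 °C, EtOH distilled off
Reagents that add atoms: triethyl orthoacetate, CCOC(C)(OCC)OCC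
Why: Johnson–Claisen rearrangement, in which the suprafacial [3,3] shift through a chair transition state with the carbinol methyl pseudo-equatorial carries the (R)-C–O stereocentre onto the ring carbon next to the gem-dimethyl group and so sets the (S)-ring stereocentre of the target (together with the E-ethylidene group).

**Step 5**
Reactants: 8 ethyl 2-[(1S,2E)-2-ethylidene-6,6-dimethylcyclohexyl]acetate
Product: 10 ethyl 2-[(1S)-2,2-dimethyl-6-oxocyclohexyl]acetate, via ozonide 9 (not isolated)
Conditions: O3, CH2Cl2, −78 °C; then Me2S, −78 °C → rt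
Reagents that add atoms: ozone, [O-][O+]=O
Why: Ozonolysis with reductive work-up cleaves the only alkene to the ring ketone under neutral conditions, which should leave the adjacent tertiary stereocentre, shielded by the quaternary carbon, untouched.

**Step 6**
Reactants: 10 ethyl 2-[(1S)-2,2-dimethyl-6-oxocyclohexyl]acetate
Product: 11 ethyl 2-[(1S)-2,2-dimethyl-6-methylidenecyclohexyl]acetate
Conditions: Zn, CH2Br2, TiCl4, THF, −40 → 5 °C (reagent aged); then 10, CH2Cl2, 0 °C → rt
Reagents that add atoms: dibromomethane, BrCBr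
Why: Lombardo methylenation, whose non-basic zinc–titanium methylene reagent converts enolisable ketones into 1,1-disubstituted alkenes without epimerising the α-carbon and is expected to leave the ester alone.

**Step 7**
Reactants: 11 ethyl 2-[(1S)-2,2-dimethyl-6-methylidenecyclohexyl]acetate
Product: 12 2-[(1S)-2,2-dimethyl-6-methylidenecyclohexyl]ethan-1-ol
Conditions: LiAlH4, Et2O, 0 °C
Reagents that add atoms: none
Why: Hydride reduction of the ester to the primary alcohol, which affects neither the alkene nor the stereocentre.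

**Step 8**
Reactants: 12 2-[(1S)-2,2-dimethyl-6-methylidenecyclohexyl]ethan-1-ol
Product: 13 (2S)-2-(2-iodoethyl)-1,1-dimethyl-3-methylidenecyclohexane
Conditions: I2, PPh3, imidazole, CH2Cl2, 0 °C → rt
Reagents that add atoms: iodine, II
Why: Appel-type iodination by SN2 displacement of the activated primary alcohol, two carbons away from the stereocentre.

**Step 9**
Reactants: 14 4-bromofuran-2(5H)-one; 15 [2-(1,3-dioxolan-2-yl)ethyl]zinc bromide
Product: 16 4-[2-(1,3-dioxolan-2-yl)ethyl]furan-2(5H)-one
Conditions: Pd(PPh3)4 (5 mol%), THF, 25 → 50 °C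
Reagents that add atoms: none
Why: Negishi coupling of a β-bromo-α,β-unsaturated lactone, which adds oxidatively to zerovalent palladium with ease, with a primary alkylzinc reagent that tolerates both lactone and acetal.

**Step 10**
Reactants: 16 4-[2-(1,3-dioxolan-2-yl)ethyl]furan-2(5H)-one
Product: 17 3-(5-oxo-2,5-dihydrofuran-3-yl)propanal
Conditions: 2 M HCl, THF/H2O, 40 °C
Reagents that add atoms: water, O
Why: Acid-catalysed acetal hydrolysis, to which the butenolide is stable.

**Step 11**
Reactants: 17 3-(5-oxo-2,5-dihydrofuran-3-yl)propanal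
Product: 18 4-(4,4-dichlorobut-3-en-1-yl)furan-2(5H)-one
Conditions: PPh3 (3 equiv), BrCCl3 (1.5 equiv), MeCN, 0 °C → rt
Reagents that add atoms: bromotrichloromethane, ClC(Cl)(Cl)Br
Why: Wittig-type gem-dichloro-olefination of the aldehyde by the non-basic ylide Ph3P=CCl2 formed from PPh3 and BrCCl3, which should not attack the lactone.

**Step 12**
Reactants: 18 4-(4,4-dichlorobut-3-en-1-yl)furan-2(5H)-one; 15 [2-(1,3-dioxolan-2-yl)ethyl]zinc bromide
Product: 20 4-[(3E)-6-(1,3-dioxolan-2-yl)-4-methylhex-3-en-1-yl]furan-2(5H)-one, via chloroalkene 19 (not isolated)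
Conditions: 15 (1.2 equiv), PdCl2(DPEphos) (5 mol%), THF/DMF, 25 → 45 °C; then Me2Zn, Pd(PtBu3)2 (5 mol%), 60 °C
Reagents that add atoms: dimethylzinc, C[Zn]C
Why: Double Negishi coupling of a 1,1-dichloro-1-alkene, in which the C–Cl bond trans to the chain reacts first with the alkylzinc under the bidentate catalyst and the remaining C–Cl bond is then methylated with retention, so that the E-alkene follows from the order of addition and no stereocentre is formed.

**Step 13**
Reactants: 20 4-[(3E)-6-(1,3-dioxolan-2-yl)-4-methylhex-3-en-1-yl]furan-2(5H)-one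
Product: 21 (4E)-4-methyl-7-(5-oxo-2,5-dihydrofuran-3-yl)hept-4-enal
Conditions: 2 M HCl, THF/H2O, 40 °C
Reagents that add atoms: water, O
Why: Acid-catalysed acetal hydrolysis under conditions that should neither isomerise the trisubstituted alkene nor open the butenolide.

**Step 14**
Reactants: 21 (4E)-4-methyl-7-(5-oxo-2,5-dihydrofuran-3-yl)hept-4-enal
Product: 22 4-[(3E)-8,8-dichloro-4-methylocta-3,7-dien-1-yl]furan-2(5H)-one
Conditions: PPh3 (3 equiv), BrCCl3 (1.5 equiv), MeCN, 0 °C → rt
Reagents that add atoms: bromotrichloromethane, ClC(Cl)(Cl)Br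
Why: Wittig-type gem-dichloro-olefination of the aldehyde as in step 11, which turns the carbonyl carbon into the future CH of the last alkene and attaches the carbon that will become the methyl-bearing sp2 centre.

**Step 15**
Reactants: 13 (2S)-2-(2-iodoethyl)-1,1-dimethyl-3-methylidenecyclohexane; 22 4-[(3E)-8,8-dichloro-4-methylocta-3,7-dien-1-yl]furan-2(5H)-one
Product: 25 4-[(3E,7E)-10-[(1S)-2,2-dimethyl-6-methylidenecyclohexyl]-4,8-dimethyldeca-3,7-dien-1-yl]furan-2(5H)-one, via alkylzinc iodide 23 (not isolated), via chloroalkene 24 (not isolated)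
Conditions: Zn dust (activated), THF/DMF, 40 °C; solution of 23 transferred to 22, PdCl2(DPEphos) (5 mol%), 25 → 45 °C; then Me2Zn, Pd(PtBu3)2 (5 mol%), 60 °C
Reagents that add atoms: dimethylzinc, C[Zn]C
Why: Zinc inserts into the primary C–I bond of 13; zerovalent palladium carrying DPEphos then adds oxidatively to the C–Cl bond of 22 that lies trans to the allylic CH2, transmetalation from 23 and reductive elimination give chloroalkene 24, and under the more active Pd(PtBu3)2 the remaining C–Cl bond is methylated by Me2Zn with retention, so the ring-side chain ends up trans and the methyl cis to the dienyl chain (E). The closest known reaction type is the trans-selective Negishi mono-alkylation of 1,1-dichloro-1-alkenes with alkylzinc halides followed by a stereoretentive second Negishi coupling, here run in one flask. No ring is closed and no stereocentre is created; the new stereo-element is the E-trisubstituted alkene, controlled by the order in which the two chlorides react. The step needs site selectivity between the two C–Cl bonds, mono- rather than double alkylation, retention in the second coupling and tolerance of the butenolide, the exocyclic alkene and the ring stereocentre: the cis CH2 substituent differentiates the chlorides sterically, the bidentate catalyst should not activate the more hindered alkenyl chloride at 45 °C, and organozinc reagents neither add to the lactone nor epimerise a centre two sp3 carbons away from zinc. In one operation the step joins the 11-carbon ring fragment and the 13-carbon butenolide fragment, brings in the last carbon atom and fixes the last element of geometry.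

**Compound list**
1 | 3-methylcyclohex-2-en-1-one | CC1=CC(=O)CCC1 | starting material
2 | bromomagnesium 3,3-dimethylcyclohex-1-en-1-olate (not isolated) | CC1(C)CCCC(O[Mg]Br)=C1 | intermediate
3 | 3,3-dimethylcyclohex-1-en-1-yl trifluoromethanesulfonate | CC1(C)CCCC(OS(=O)(=O)C(F)(F)F)=C1 | intermediate
4 | 1-(1-ethoxyethenyl)-3,3-dimethylcyclohex-1-ene (not isolated) | CCOC(=C)C1=CC(C)(C)CCC1 | intermediate
5 | 1-(3,3-dimethylcyclohex-1-en-1-yl)ethan-1-one | CC(=O)C1=CC(C)(C)CCC1 | intermediate
6 | (1R)-1-(3,3-dimethylcyclohex-1-en-1-yl)ethan-1-ol | C[C@@H](O)C1=CC(C)(C)CCC1 | intermediate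
7 | 1-[(1R)-1-(1-ethoxyethenyloxy)ethyl]-3,3-dimethylcyclohex-1-ene (not isolated) | CCOC(=C)O[C@H](C)C1=CC(C)(C)CCC1 | intermediate
8 | ethyl 2-[(1S,2E)-2-ethylidene-6,6-dimethylcyclohexyl]acetate | C/C=C1\CCCC(C)(C)[C@@H]1CC(=O)OCC | intermediate
9 | ethyl 2-[(6S)-3,7,7-trimethyl-1,2,4-trioxaspiro[4.5]decan-6-yl]acetate (ozonide, mixture at the two acetal carbons, not isolated) | CC1OOC2(O1)CCCC(C)(C)[C@@H]2CC(=O)OCC | intermediate
10 | ethyl 2-[(1S)-2,2-dimethyl-6-oxocyclohexyl]acetate | O=C1CCCC(C)(C)[C@@H]1CC(=O)OCC | intermediate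
11 | ethyl 2-[(1S)-2,2-dimethyl-6-methylidenecyclohexyl]acetate | C=C1CCCC(C)(C)[C@@H]1CC(=O)OCC | intermediate
12 | 2-[(1S)-2,2-dimethyl-6-methylidenecyclohexyl]ethan-1-ol | C=C1CCCC(C)(C)[C@@H]1CCO | intermediate
13 | (2S)-2-(2-iodoethyl)-1,1-dimethyl-3-methylidenecyclohexane | C=C1CCCC(C)(C)[C@@H]1CCI | intermediate
14 | 4-bromofuran-2(5H)-one | O=C1OCC(Br)=C1 | starting material
15 | [2-(1,3-dioxolan-2-yl)ethyl]zinc bromide | Br[Zn]CCC1OCCO1 | starting material
16 | 4-[2-(1,3-dioxolan-2-yl)ethyl]furan-2(5H)-one | O=C1OCC(CCC2OCCO2)=C1 | intermediate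
17 | 3-(5-oxo-2,5-dihydrofuran-3-yl)propanal | O=CCCC1=CC(=O)OC1 | intermediate
18 | 4-(4,4-dichlorobut-3-en-1-yl)furan-2(5H)-one | ClC(Cl)=CCCC1=CC(=O)OC1 | intermediate
19 | 4-[(3Z)-4-chloro-6-(1,3-dioxolan-2-yl)hex-3-en-1-yl]furan-2(5H)-one (not isolated) | O=C1OCC(CC/C=C(\Cl)CCC2OCCO2)=C1 | intermediate
20 | 4-[(3E)-6-(1,3-dioxolan-2-yl)-4-methylhex-3-en-1-yl]furan-2(5H)-one | O=C1OCC(CC/C=C(\C)CCC2OCCO2)=C1 | intermediate
21 | (4E)-4-methyl-7-(5-oxo-2,5-dihydrofuran-3-yl)hept-4-enal | O=CCC/C(C)=C/CCC1=CC(=O)OC1 | intermediate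
22 | 4-[(3E)-8,8-dichloro-4-methylocta-3,7-dien-1-yl]furan-2(5H)-one | ClC(Cl)=CCC/C(C)=C/CCC1=CC(=O)OC1 | intermediate
23 | {2-[(1S)-2,2-dimethyl-6-methylidenecyclohexyl]ethyl}zinc iodide (not isolated) | C=C1CCCC(C)(C)[C@@H]1CC[Zn]I | intermediate
24 | 4-[(3E,7Z)-8-chloro-10-[(1S)-2,2-dimethyl-6-methylidenecyclohexyl]-4-methyldeca-3,7-dien-1-yl]furan-2(5H)-one (not isolated) | C=C1CCCC(C)(C)[C@@H]1CC/C(Cl)=C/CC/C(C)=C/CCC1=CC(=O)OC1 | intermediate
25 | 4-[(3E,7E)-10-[(1S)-2,2-dimethyl-6-methylidenecyclohexyl]-4,8-dimethyldeca-3,7-dien-1-yl]furan-2(5H)-one | C=C1CCCC(C)(C)[C@@H]1CC/C(C)=C/CC/C(C)=C/CCC1=CC(=O)OC1 | target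

**Step count and risks**
Total step count: 15. Longest linear sequence: 9 steps (steps 1–8, then step 15).

Steps most likely to fail:

1. Step 15. The two C–Cl bonds may not be differentiated cleanly (double alkylation or attack at the cis C–Cl bond), the alkylpalladium intermediate may lose a β-hydride, or geometry may erode in the second coupling. Fallback: the two bond formations are decoupled and the first is moved to boron. Setting out from 13, iodine–lithium exchange (t-BuLi, Et2O, −78 °C) should give {2-[(1S)-2,2-dimethyl-6-methylidenecyclohexyl]ethyl}lithium F1, which is trapped with 9-methoxy-9-borabicyclo[3.3.1]nonane as lithium 9-{2-[(1S)-2,2-dimethyl-6-methylidenecyclohexyl]ethyl}-9-methoxy-9-boranuidabicyclo[3.3.1]nonane F2. B-alkyl Suzuki–Miyaura coupling of F2 with 22 (Pd2(dba)3, Xantphos, K3PO4, THF/H2O, 60 °C) should give chloroalkene 24, where the fallback comes back to the route; 24 is isolated, freed from isomers, and methylated on its own (Me2Zn, Pd(PtBu3)2, THF, 60 °C) to 25.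

2. Step 12. The same selectivity problems as in step 15 arise on the small dichloride 18, and excess alkylzinc may compete with Me2Zn in the second coupling. Fallback: the E-alkene is made by a Claisen rearrangement instead. Setting out from 17, Nozaki–Hiyama–Kishi addition of 2-bromopropene (CrCl2, NiCl2 cat., DMF) should give 4-(3-hydroxy-4-methylpent-4-en-1-yl)furan-2(5H)-one F3 (racemic, its stereocentre is destroyed later). Vinyl exchange with ethyl vinyl ether under Hg(OAc)2 catalysis gives 4-[3-(ethenyloxy)-4-methylpent-4-en-1-yl]furan-2(5H)-one F4, and heating (toluene, sealed tube, 150 °C) should rearrange it through a chair transition state with the chain pseudo-equatorial to the E-aldehyde 21, where the fallback comes back to the route.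

3. Step 4. The rearrangement forms a bond next to a quaternary carbon and may be slow at 140 °C under acid, so that dehydration of the allylic alcohol or ionisation with loss of chirality transfer competes; the pathway with the methyl pseudo-axial would also erode the enantiomeric purity. Fallback: a low-temperature ester enolate rearrangement. Setting out from 6, acetylation (Ac2O, Et3N, DMAP) gives (1R)-1-(3,3-dimethylcyclohex-1-en-1-yl)ethyl acetate F5. LDA and Me3SiCl (THF, −78 °C) give 1-[(1R)-1-{[1-(trimethylsilyloxy)ethenyl]oxy}ethyl]-3,3-dimethylcyclohex-1-ene F6, which on warming should undergo the Ireland–Claisen rearrangement to trimethylsilyl 2-[(1S,2E)-2-ethylidene-6,6-dimethylcyclohexyl]acetate F7. Aqueous work-up gives 2-[(1S,2E)-2-ethylidene-6,6-dimethylcyclohexyl]acetic acid F8, and esterification (EtI, K2CO3, DMF) returns to the route at 8.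

**Further compounds**
F1 | step 15 | {2-[(1S)-2,2-dimethyl-6-methylidenecyclohexyl]ethyl}lithium | C=C1CCCC(C)(C)[C@@H]1CC[Li]
F2 | step 15 | lithium 9-{2-[(1S)-2,2-dimethyl-6-methylidenecyclohexyl]ethyl}-9-methoxy-9-boranuidabicyclo[3.3.1]nonane | [Li+].C=C1CCCC(C)(C)[C@@H]1CC[B-]1(OC)C2CCCC1CCC2
F3 | step 12 | 4-(3-hydroxy-4-methylpent-4-en-1-yl)furan-2(5H)-one | CC(=C)C(O)CCC1=CC(=O)OC1
F4 | step 12 | 4-[3-(ethenyloxy)-4-methylpent-4-en-1-yl]furan-2(5H)-one | CC(=C)C(OC=C)CCC1=CC(=O)OC1
F5 | step 4 | (1R)-1-(3,3-dimethylcyclohex-1-en-1-yl)ethyl acetate | CC(=O)O[C@H](C)C1=CC(C)(C)CCC1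
F6 | step 4 | 1-[(1R)-1-{[1-(trimethylsilyloxy)ethenyl]oxy}ethyl]-3,3-dimethylcyclohex-1-ene | C=C(O[Si](C)(C)C)O[C@H](C)C1=CC(C)(C)CCC1
F7 | step 4 | trimethylsilyl 2-[(1S,2E)-2-ethylidene-6,6-dimethylcyclohexyl]acetate | C/C=C1\CCCC(C)(C)[C@@H]1CC(=O)O[Si](C)(C)C
F8 | step 4 | 2-[(1S,2E)-2-ethylidene-6,6-dimethylcyclohexyl]acetic acid | C/C=C1\CCCC(C)(C)[C@@H]1CC(=O)O
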